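**Plan**
- Cuts: the two interflavan C4–C8 bonds (leaving three identical 2,3-cis flavan-3-ol units); then, within the unit, the C3–C4 bond of ring C and the O1–C2 ether bond, back to a ring-A salicylaldehyde and a ring-B nitrostyrene.
- Enabling feature: C3 of ring C carries oxygen and lies between C2 (on O1, bearing ring B) and C4 (benzylic to the phloroglucinol ring A). With a nitro group standing in for that oxygen, C3 becomes a nitronate carbon that closes ring C onto the ring-A aldehyde carbon C4.
- Forward: ring C is closed first (oxa-Michael, C3–C4 nitro-aldol, dehydration); NO2 and the C3=C4 bond are then traded for a C3 ketone. One monomer serves as lower, middle and upper unit, and the chain is joined from the lower unit upward by two C4→C8 arylations.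
- Stereochemistry: C2 and C3 (2R,3R, cis) are set together by dynamic kinetic resolution in the asymmetric transfer hydrogenation of the C2-labile flavan-3-one. C4 of the middle and upper units (4β, trans to 3-OH) comes from attack of C8 on the C4 cation anti to the axial 3-OH.
- Helpers: NO2 at C3 (leaves as ammonia), 2-ethoxyethoxy at C4 (leaving group), nine benzyl ethers (hydrogenolysis last).

Key step: step 3

Remark on the target: the SMILES is read as three (2R,3R)-epiafzelechin units joined by two 4β→8 bonds (upper C4 R, middle C4 S by the sequence rule, both 3,4-trans).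
Assumption: in step 5 the (R,R)-TsDPEN ruthenium catalyst is taken to give the 3R alcohol; if a first run shows the opposite sense, the (S,S) catalyst is used and nothing else changes.

**Step 1**
Reactants: 1 2,4,6-trihydroxybenzaldehyde
Product: 2 2,4-bis(benzyloxy)-6-hydroxybenzaldehyde
Conditions: BnBr (2.1 equiv), K2CO3, DMF, 0 °C to rt
Reagents that add atoms: benzyl bromide, BrCc1ccccc1
Why: Williamson etherification, in which the 4-OH and one ortho-OH are alkylated while the remaining ortho-OH, hydrogen-bonded to the aldehyde carbonyl, is the least nucleophilic and stays free as the later ring oxygen O1.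

**Step 2**
Reactants: 3 4-(benzyloxy)benzaldehyde; 4 nitromethane
Product: 5 (E)-1-(benzyloxy)-4-(2-nitroethenyl)benzene
Conditions: NH4OAc (cat.), AcOH, 100 °C
Reagents that add atoms: none
Why: Henry (nitro-aldol) condensation with dehydration in the same pot, which should give the conjugated, thermodynamically preferred E-nitroalkene.

**Step 3**
Reactants: 2 2,4-bis(benzyloxy)-6-hydroxybenzaldehyde; 5 (E)-1-(benzyloxy)-4-(2-nitroethenyl)benzene
Product: 8 rac-5,7-bis(benzyloxy)-2-[4-(benzyloxy)phenyl]-3-nitro-2H-chromene, via oxa-Michael adduct 6 (not isolated), via nitro-aldol adduct 7 (not isolated)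
Conditions: DABCO (0.5 equiv), 4 Å molecular sieves, toluene, 80 °C
Reagents that add atoms: none
Why: DABCO deprotonates the hydrogen-bonded phenol of 2 and the phenoxide adds through oxygen to the β-carbon of nitroalkene 5 (oxa-Michael), which forms O1–C2 and leaves nitronate 6, whose carbon (the later C3) attacks the neighbouring aldehyde carbon (the later C4) in an intramolecular nitro-aldol (Henry) reaction to give 7, and E1cB loss of water gives the conjugated nitroalkene 8. The closest known reaction type is the tandem oxa-Michael/Henry/dehydration synthesis of 2-aryl-3-nitro-2H-chromenes from salicylaldehydes and β-nitrostyrenes. Ring C is closed in the 6-exo-trig mode by the C3–C4 bond. C2 is the only stereocentre that survives and it is formed racemic on purpose, because it becomes epimerisable at the ketone stage and is fixed only in step 5, while the C3 and C4 centres of 7 are erased by the dehydration. The step needs O- rather than C-attack of the phenoxide and forward ring closure rather than retro-oxa-Michael cleavage; the formyl group lowers the carbon nucleophilicity of ring A, and the irreversible dehydration drains both reversible additions. The electron-rich, doubly ortho-substituted aldehyde is a poor electrophile, but the attack is intramolecular and the resulting benzylic alcohol should dehydrate easily because of the donor groups on ring A.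

**Step 4**
Reactants: 8 rac-5,7-bis(benzyloxy)-2-[4-(benzyloxy)phenyl]-3-nitro-2H-chromene
Product: 10 rac-5,7-bis(benzyloxy)-2-[4-(benzyloxy)phenyl]chroman-3-one, via chroman-3-imine 9 (not isolated)
Conditions: Fe powder (excess), AcOH/EtOH/H2O, 60 °C, N2
Reagents that add atoms: water, O
Why: Dissolving-metal reduction of a conjugated nitroalkene (reductive Nef-type nitroalkene-to-ketone conversion), in which zerovalent iron in acetic acid reduces the C3=C4–NO2 unit to imine 9 and water hydrolyses it to the C3 ketone, the benzyl ethers and the C2–O1 ether being inert and C2 staying racemic.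

**Step 5**
Reactants: 10 rac-5,7-bis(benzyloxy)-2-[4-(benzyloxy)phenyl]chroman-3-one
Product: 12 (2R,3R)-5,7-bis(benzyloxy)-2-[4-(benzyloxy)phenyl]chroman-3-ol, via enol 11 (not isolated)
Conditions: RuCl[(R,R)-TsDPEN](p-cymene) (2 mol %), HCO2H/Et3N (5:2), EtOAc, 40 °C
Reagents that add atoms: none
Why: Noyori–Ikariya asymmetric transfer hydrogenation under dynamic kinetic resolution, in which the C2–H (flanked by the carbonyl, ring B and O1) epimerises through enol 11 faster than the ketone is reduced and the catalyst reduces the 2R ketone with hydride delivery to C3 from the face opposite ring B, so that C2 (R) and C3 (R) are set together as the 2,3-cis alcohol.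

**Step 6**
Reactants: 12 (2R,3R)-5,7-bis(benzyloxy)-2-[4-(benzyloxy)phenyl]chroman-3-ol
Product: 13 (2R,3R,4S)-5,7-bis(benzyloxy)-2-[4-(benzyloxy)phenyl]-4-(2-ethoxyethoxy)chroman-3-ol
Conditions: DDQ (2 equiv), 2-ethoxyethanol (5 equiv), CH2Cl2, rt
Reagents that add atoms: 2-ethoxyethanol, CCOCCO
Why: DDQ benzylic oxidation, in which hydride is abstracted from the C4 methylene activated by the 5,7-dioxygenated ring A and the alcohol adds at C4 trans to the axial 3-OH (4β); this centre is only a leaving-group site, since C4 is ionised again in steps 7 and 8.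

**Step 7**
Reactants: 13 (2R,3R,4S)-5,7-bis(benzyloxy)-2-[4-(benzyloxy)phenyl]-4-(2-ethoxyethoxy)chroman-3-ol; 12 (2R,3R)-5,7-bis(benzyloxy)-2-[4-(benzyloxy)phenyl]chroman-3-ol (4 equiv)
Product: 14 hexa-O-benzyl epiafzelechin-(4β→8)-epiafzelechin
Conditions: TMSOTf (0.2 equiv), CH2Cl2, −78 °C; then aq NaHCO3
Reagents that add atoms: none
Why: Lewis-acid-mediated Friedel–Crafts arylation of a flavan-4-yl cation (the standard proanthocyanidin coupling), in which the ring-A-stabilised C4 cation is attacked by C8, the most nucleophilic position of 12, anti to the quasi-axial 3-OH of the 2,3-cis unit, which sets the new C4 centre 3,4-trans (4β), while the excess of 12 suppresses further chain growth.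

**Step 8**
Reactants: 13 (2R,3R,4S)-5,7-bis(benzyloxy)-2-[4-(benzyloxy)phenyl]-4-(2-ethoxyethoxy)chroman-3-ol; 14 hexa-O-benzyl epiafzelechin-(4β→8)-epiafzelechin (2 equiv)
Product: 15 nona-O-benzyl epiafzelechin-(4β→8)-epiafzelechin-(4β→8)-epiafzelechin
Conditions: TMSOTf (0.2 equiv), CH2Cl2, −78 to −40 °C; then aq NaHCO3
Reagents that add atoms: none
Why: The same cation arylation, in which C8 of the upper unit of 14 is the most reactive free ring position (the C6 positions are less nucleophilic) and attack anti to the 3-OH of the incoming unit sets its C4 as 4β (4R).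

**Step 9**
Reactants: 15 nona-O-benzyl epiafzelechin-(4β→8)-epiafzelechin-(4β→8)-epiafzelechin
Product: 16 epiafzelechin-(4β→8)-epiafzelechin-(4β→8)-epiafzelechin
Conditions: H2 (1 atm), Pd(OH)2/C, THF/MeOH/H2O, rt
Reagents that add atoms: none
Why: Catalytic hydrogenolysis of the nine benzyl ethers under neutral conditions, which should leave the acid-labile interflavan bonds and all eight stereocentres untouched.

**Compound list**
1 | 2,4,6-trihydroxybenzaldehyde | O=Cc1c(O)cc(O)cc1O | starting material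
2 | 2,4-bis(benzyloxy)-6-hydroxybenzaldehyde | O=Cc1c(O)cc(OCc2ccccc2)cc1OCc1ccccc1 | intermediate
3 | 4-(benzyloxy)benzaldehyde | O=Cc1ccc(OCc2ccccc2)cc1 | starting material
4 | nitromethane | C[N+](=O)[O-] | starting material
5 | (E)-1-(benzyloxy)-4-(2-nitroethenyl)benzene | [O-][N+](=O)/C=C/c1ccc(OCc2ccccc2)cc1 | intermediate
6 | 2,4-bis(benzyloxy)-6-{1-[4-(benzyloxy)phenyl]-2-nitroethoxy}benzaldehyde (oxa-Michael adduct, racemic) | O=Cc1c(OC(C[N+](=O)[O-])c2ccc(OCc3ccccc3)cc2)cc(OCc2ccccc2)cc1OCc1ccccc1 | intermediate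
7 | 5,7-bis(benzyloxy)-2-[4-(benzyloxy)phenyl]-3-nitrochroman-4-ol (nitro-aldol adduct, stereoisomer mixture) | OC1c2c(OCc3ccccc3)cc(OCc3ccccc3)cc2OC(c2ccc(OCc3ccccc3)cc2)C1[N+](=O)[O-] | intermediate
8 | rac-5,7-bis(benzyloxy)-2-[4-(benzyloxy)phenyl]-3-nitro-2H-chromene | [O-][N+](=O)C1=Cc2c(OCc3ccccc3)cc(OCc3ccccc3)cc2OC1c1ccc(OCc2ccccc2)cc1 | intermediate
9 | 5,7-bis(benzyloxy)-2-[4-(benzyloxy)phenyl]chroman-3-imine (racemic) | N=C1Cc2c(OCc3ccccc3)cc(OCc3ccccc3)cc2OC1c1ccc(OCc2ccccc2)cc1 | intermediate
10 | rac-5,7-bis(benzyloxy)-2-[4-(benzyloxy)phenyl]chroman-3-one | O=C1Cc2c(OCc3ccccc3)cc(OCc3ccccc3)cc2OC1c1ccc(OCc2ccccc2)cc1 | intermediate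
11 | 5,7-bis(benzyloxy)-2-[4-(benzyloxy)phenyl]-4H-chromen-3-ol (enol of 10) | OC1=C(c2ccc(OCc3ccccc3)cc2)Oc2cc(OCc3ccccc3)cc(OCc3ccccc3)c2C1 | intermediate
12 | (2R,3R)-5,7-bis(benzyloxy)-2-[4-(benzyloxy)phenyl]chroman-3-ol (5,7,4'-tri-O-benzylepiafzelechin) | c1ccccc1COc1cc(OCc2ccccc2)c2c(c1)O[C@H](c1ccc(OCc3ccccc3)cc1)[C@H](O)C2 | intermediate
13 | (2R,3R,4S)-5,7-bis(benzyloxy)-2-[4-(benzyloxy)phenyl]-4-(2-ethoxyethoxy)chroman-3-ol | CCOCCO[C@H]1c2c(OCc3ccccc3)cc(OCc3ccccc3)cc2O[C@H](c2ccc(OCc3ccccc3)cc2)[C@@H]1O | intermediate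
14 | hexa-O-benzyl epiafzelechin-(4β→8)-epiafzelechin (all phenols benzylated, both 3-OH free) | c1ccccc1COc1ccc([C@H]2Oc3c(c(OCc4ccccc4)cc(OCc4ccccc4)c3)[C@H](c3c(OCc4ccccc4)cc(OCc4ccccc4)c4c3O[C@H](c3ccc(OCc5ccccc5)cc3)[C@H](O)C4)[C@H]2O)cc1 | intermediate
15 | nona-O-benzyl epiafzelechin-(4β→8)-epiafzelechin-(4β→8)-epiafzelechin (all phenols benzylated, three 3-OH free) | c1ccccc1COc1ccc([C@H]2Oc3c(c(OCc4ccccc4)cc(OCc4ccccc4)c3[C@H]3c4c(OCc5ccccc5)cc(OCc5ccccc5)cc4O[C@H](c4ccc(OCc5ccccc5)cc4)[C@@H]3O)[C@H](c3c(OCc4ccccc4)cc(OCc4ccccc4)c4c3O[C@H](c3ccc(OCc5ccccc5)cc3)[C@H](O)C4)[C@H]2O)cc1 | intermediate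
16 | epiafzelechin-(4β→8)-epiafzelechin-(4β→8)-epiafzelechin | Oc1ccc([C@H]2Oc3c(c(O)cc(O)c3[C@H]3c4c(O)cc(O)cc4O[C@H](c4ccc(O)cc4)[C@@H]3O)[C@H](c3c(O)cc(O)c4c3O[C@H](c3ccc(O)cc3)[C@H](O)C4)[C@H]2O)cc1 | target

**Count**
Total steps: 9. Longest linear sequence: 8 steps (1, 3, 4, 5, 6, 7, 8, 9); step 2 is a one-step branch.

**Steps most likely to fail**

Step 5. Epimerisation at C2 may be slower than reduction, so that the process stalls as a simple kinetic resolution, or the catalyst may discriminate the two faces of C3 poorly. The fallback sets out from 10 and replaces catalytic control by resolution. Reduction with LiBH(s-Bu)3 in THF at −78 °C (hydride anti to ring B, as precedented for benzylated flavan-3-ones) should give the racemic 2,3-cis alcohol F1. Esterification with (S)-2-methoxy-2-phenylacetic acid (DCC, DMAP) gives the diastereomeric esters, the (2R,3R) ester F2 and the (2S,3S) ester F3, which are separated by chromatography or crystallisation. Saponification of F2 (LiOH, THF/H2O) returns to the route at 12.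

Step 3. The nitro-aldol closure onto the electron-rich, doubly ortho-substituted aldehyde may be too slow, letting the oxa-Michael step reverse and the nitroalkene polymerise. The fallback sets out from 2 and builds ring C without the nitro group. Condensation with (E)-2-[4-(benzyloxy)phenyl]ethenylboronic acid and catalytic dibenzylamine (Petasis-type vinyl transfer, loss of the amine to an ortho-quinone methide, oxa-6π electrocyclisation) should give 5,7-bis(benzyloxy)-2-[4-(benzyloxy)phenyl]-2H-chromene F4. Hydroboration and oxidation (BH3·THF, then H2O2/NaOH) gives the racemic 2,3-trans flavan-3-ol F5, and Dess–Martin oxidation returns to the route at 10.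

Step 8. The cation may attack C6 positions, and 13, whose own C8 is free, may condense with itself, so that regiocontrol and chain length are lost. The fallback sets out from 12 and blocks C8 of the electrophile. Bromination with NBS in CH2Cl2 at −78 °C gives the 8-bromo monomer F6, and DDQ with 2-ethoxyethanol gives the 8-bromo C4 ether F7, which cannot self-condense. TMSOTf-mediated coupling of F7 with 14 gives the 8-bromo nonabenzyl trimer F8. Hydrogenolysis (H2, Pd(OH)2/C, Et3N) removes bromine and all benzyl groups together and comes back to the route at 16.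

**Further compounds**
F1 | step 5 | rac-(2R*,3R*)-5,7-bis(benzyloxy)-2-[4-(benzyloxy)phenyl]chroman-3-ol (both enantiomers) | c1ccccc1COc1cc(OCc2ccccc2)c2c(c1)O[C@H](c1ccc(OCc3ccccc3)cc1)[C@H](O)C2.c1ccccc1COc1cc(OCc2ccccc2)c2c(c1)O[C@@H](c1ccc(OCc3ccccc3)cc1)[C@@H](O)C2
F2 | step 5 | (2R,3R)-5,7-bis(benzyloxy)-2-[4-(benzyloxy)phenyl]chroman-3-yl (S)-2-methoxy-2-phenylacetate | c1ccccc1COc1cc(OCc2ccccc2)c2c(c1)O[C@H](c1ccc(OCc3ccccc3)cc1)[C@H](OC(=O)[C@@H](OC)c1ccccc1)C2
F3 | step 5 | (2S,3S)-5,7-bis(benzyloxy)-2-[4-(benzyloxy)phenyl]chroman-3-yl (S)-2-methoxy-2-phenylacetate | c1ccccc1COc1cc(OCc2ccccc2)c2c(c1)O[C@@H](c1ccc(OCc3ccccc3)cc1)[C@@H](OC(=O)[C@@H](OC)c1ccccc1)C2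
F4 | step 3 | rac-5,7-bis(benzyloxy)-2-[4-(benzyloxy)phenyl]-2H-chromene | C1(c2ccc(OCc3ccccc3)cc2)Oc2cc(OCc3ccccc3)cc(OCc3ccccc3)c2C=C1
F5 | step 3 | rac-(2R*,3S*)-5,7-bis(benzyloxy)-2-[4-(benzyloxy)phenyl]chroman-3-ol (both enantiomers) | c1ccccc1COc1cc(OCc2ccccc2)c2c(c1)O[C@H](c1ccc(OCc3ccccc3)cc1)[C@@H](O)C2.c1ccccc1COc1cc(OCc2ccccc2)c2c(c1)O[C@@H](c1ccc(OCc3ccccc3)cc1)[C@H](O)C2
F6 | step 8 | (2R,3R)-5,7-bis(benzyloxy)-2-[4-(benzyloxy)phenyl]-8-bromochroman-3-ol | c1ccccc1COc1cc(OCc2ccccc2)c2c(c1Br)O[C@H](c1ccc(OCc3ccccc3)cc1)[C@H](O)C2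
F7 | step 8 | (2R,3R,4S)-5,7-bis(benzyloxy)-2-[4-(benzyloxy)phenyl]-8-bromo-4-(2-ethoxyethoxy)chroman-3-ol | CCOCCO[C@H]1c2c(OCc3ccccc3)cc(OCc3ccccc3)c(Br)c2O[C@H](c2ccc(OCc3ccccc3)cc2)[C@@H]1O
F8 | step 8 | nona-O-benzyl epiafzelechin-(4β→8)-epiafzelechin-(4β→8)-epiafzelechin carrying bromine at C8 of the upper unit | c1ccccc1COc1ccc([C@H]2Oc3c(c(OCc4ccccc4)cc(OCc4ccccc4)c3[C@H]3c4c(OCc5ccccc5)cc(OCc5ccccc5)c(Br)c4O[C@H](c4ccc(OCc5ccccc5)cc4)[C@@H]3O)[C@H](c3c(OCc4ccccc4)cc(OCc4ccccc4)c4c3O[C@H](c3ccc(OCc5ccccc5)cc3)[C@H](O)C4)[C@H]2O)cc1
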